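The numbers in the tables come from a simulation on assumed constants; scatter was added.

**Constant loss.** Elm, ash and the flask share one catalyst charge, 8.3 mM, and what should carry over between them is the fractional loss of target per minute, read late in each run. Your hunch of plain late decay agrees with that, so the quick number comes from solving both ends and joining them.

all flasks: gas phase 200 mM (held); catalyst 8.3 mM
- elm: substrate 0.80 M; run made earlier
- ash: substrate 1.8 M; run made earlier
- flask: substrate 1.2 M; time 20 min

| run | time / min | target / % | substrate / % |
|---|---|---|---|
| elm | 2.50 | 31.7 | 5.8 |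
| elm | 5.00 | 31.3 | 0.3 |
| elm | 8.00 | 25.7 | 0.5 |
| elm | 10.0 | 22.8 | 0 |
| elm | 12.0 | 19.5 | 0.5 |
| ash | 1.00 | 9.5 | 18.3 |
| ash | 3.00 | 17.6 | 2.2 |
| ash | 6.00 | 16.0 | 0 |
| ash | 8.00 | 14.6 | 0 |
| ash | 12.0 | 10.8 | 0 |

(standard deviation of a reading: 0.5 percentage points)

- at the start none of the gas phase is in solution

* the target standing at 20 min, as a percentage of the substrate charged
* concentration of dissolved gas in solution at 20 min, in percent of saturation

**Late end.** With substrate at 0.3 % by 5.00 min, elm's target falls from 31.3 % to 19.5 % at 12.0 min, which gives 0.0676 min⁻¹ as the decay constant, a pseudo-first-order constant for target loss. Ash reads 0.0655 min⁻¹, close to elm's.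

**Early end.** Run back to zero time, elm starts from 43.9 % and ash from 24.0 %. The flask's charge is the geometric mean of theirs, so I take the same mean, 32.5 %, and 20 min of decay leaves 8.40 %.

**Dissolved gas.** Ash's first 1.00 min draws at least 0.171 M min⁻¹ from a solution that starts without dissolved gas. If the crossing into solution goes with the deficit from saturation, its time constant is at most 1.17 min, shorter than 20 min. Even charging the flask's target loss against the gas leaves 96.0 % of saturation.

**Result.** The forecast gives 8.4 %, as here, but a lower 85 % for the gas: “I expect it near saturation, though this is loosely constrained”. The flask gives 10.0 % and 100 %.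

    gas phase ⇌ dissolved gas, rate k1*(csat - [dissolved gas]) (kL = 0.0220 s⁻¹)
    substrate + dissolved gas + catalyst → catalyst + target (k = 18.0 L² mol⁻² s⁻¹)
    target + catalyst ⇌ isomer of the product + catalyst, rate k3*[catalyst]*[target] forward; the back reaction follows from the equilibrium constant (K = 4.90, k = 0.150 L mol⁻¹ s⁻¹)
    2 substrate → homo dimer (k = 0.0160 L mol⁻¹ s⁻¹)

**Five minutes.** For the same flask read at 5.0 min, 32.5 % and 0.0676 min⁻¹ give 23.1 % of target, and the flask read then gives 23.7 %, with substrate at 0.11 %. From that reading to 20 min, the flask's target falls at 0.0572 min⁻¹, slower than 0.0676 min⁻¹, and ends at 10.0 % against 8.40 % reckoned. Left to 200 min, the flask holds 5.22 % of target beside 25.6 % of isomer of the product.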